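The closed, stirred vessel holds substrate and reagent at fixed volume and temperature, with a trace of free catalyst that turns over while it survives.

in all of them: free catalyst 0.13 mol%
- Tuesday's: substrate 0.17 M; reagent 1 equiv; temperature −5 °C; run made earlier
- Friday's: substrate 0.17 M; reagent 4 equiv; temperature 25 °C; run made earlier
- Thursday's: substrate 0.085 M; reagent 2 equiv; temperature −5 °C; run made earlier
- green: substrate 0.17 M; reagent 2.00 equiv; temperature 25 °C; time 40 min
- grey: substrate 0.17 M; reagent 2.00 equiv; temperature 0 °C; time 40 min
- teal: substrate 0.17 M; reagent 2.00 equiv; temperature 50 °C; time 40 min

- Tuesday's (time / min: product / %, substrate / %): 20.0: 84.3, 17.4; 50.0: 90.9, 8.5; 80.0: 92.2, 7.6; 120: 94.6, 6.0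
- Friday's (time / min: product / %, substrate / %): 2.50: 98.7, 0; 6.00: 100.2, 0.6; 15.0: 100.3, 1.0; 30.0: 100.7, 0.5
- Thursday's (time / min: product / %, substrate / %): 12.0: 73.4, 26.7; 25.0: 89.1, 9.5; 60.0: 98.6, 3.4; 120: 100.1, 0.6

(standard deviation of a reading: 1 percentage point)

- the flask that comes out highest in amount of product, in percent of the substrate charged, or "all alike" when all lie within 1.5 percentage points (green / grey / teal / all alike)
- product at the end, in percent of the substrate charged, green
- product at the end, in percent of the substrate charged, grey
- product at the end, in percent of the substrate charged, teal

- the analysis behind the earlier runs scatters by 1 percentage point, standard deviation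
- what may be going on: substrate + reagent + free catalyst -> product + free catalyst; free catalyst + product -> spent catalyst A; free catalyst -> spent catalyst B

Take the main step first, as first order in c(substrate), c(reagent) and c(free catalyst), and reckon with the fraction left. Let the catalyst dose D be the time integral of rate constant times c(free catalyst). With equal charges, the reciprocal of the fraction of substrate left, less one, equals D times c(substrate) charged. With unequal charges, the ln of fraction of reagent left over fraction of substrate left equals D times the difference of the charges.

Tuesday's reading at 20.0 min gives 27.9 M⁻¹. A catalyst that lasted would carry this to 168 M⁻¹ at 120 min, with substrate left at 3.39%. Adding the loss of free catalyst allows for the reading of 6.0% there: the dose read from Tuesday's flask is 92.2 M⁻¹, lower, so as read, D in Tuesday's flask grows more slowly than time.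

Warmth comes last, and 25 °C offers only a floor. Friday's highest substrate reading, 1.0%, gives D of at least about 8.47 M⁻¹. In green the difference of the charges is a third of Friday's, so that floor, taken over to green, leaves substrate, the limiting reagent, at 13.4%, and this reckoning puts green's product at about 86.6% or more. Tuesday's dose at 20.0 min, taken over unchanged to grey, gives an exponent of 4.75, so this reckoning leaves grey 0.436% of its substrate. No run gives a dose at 50 °C, so this reckoning has no number for teal.

The forecast names grey as highest, with green 99% (94% to 100.5%), grey 99.5% (97.5% to 100.5%) and teal 96% (80% to 100.5%): “Teal is the uncertain one, so I lean to grey as highest”. Its green range starts higher than the floor reckoned here.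

The flasks give green 93.5%, grey 99.9% and teal 48.4%, so grey is highest.

    substrate + reagent + free catalyst → product + free catalyst, rate k1*[substrate]*[reagent]*[free catalyst]/(1 + ([substrate]/sat1)) (0.340 M, k = 49000 M⁻² min⁻¹, Ea = 37.0 kJ mol⁻¹)
    free catalyst + product → spent catalyst A (k = 0.860 M⁻¹ min⁻¹, Ea = 54.0 kJ mol⁻¹)
    free catalyst → spent catalyst B (k = 0.660 min⁻¹, Ea = 90.0 kJ mol⁻¹)
    (constants at 25 °C)

Teal stops with 52% of its substrate and 76% of its reagent unused and free catalyst at 0%, and a tenfold time changes nothing. Those fractions, reckoned the same way, give teal a dose of 2.26 M⁻¹, against 12.4 M⁻¹ in green and 92.2 M⁻¹ read from Tuesday's flask. The main reason for teal's low product is the conversion of free catalyst into spent catalyst B: with that step struck out, teal reaches 99.9%. The same flask as green with 0.500 equiv of reagent, reckoned the same way, shows a dose of 11.3 M⁻¹ and ends at 38.2% product.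

The readings were computed for substances that don't exist.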